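## The problem

Target 20 is a monocyclic oxolane, numbered here O1, C2 (4-hydroxyphenyl), C3 (acetoxymethyl carbon C6), C4 (side-chain carbon C7 with an acetoxy group and the 4-methoxyphenyl ring) and C5 (CH2). No ring fusion has to be built. The work lies in the branched chain C7–C4(–C5)–C3(–C6)–C2, whose two aryl ends differ only in OH against OMe and so must arrive in separate steps, the phenol masked. Four stereocentres are needed: the ring substituents are all-trans (2R,3S,4R) and C7 is S. C3 and C4 are vicinal and trans, so one can direct the other if both are made on a ring. C2 is trans to C3 in what is also the more stable arrangement, so it can be set late from C3 and C4. C7 lies outside the ring and can only be governed by C4 through 1,2-induction. The fragile groups are the two acetates, the free phenol, and two para-oxygenated benzylic C–O bonds (C2–O1 and C7–OAc) that ionise in acid and break on hydrogenolysis; this excludes benzyl protection and any strong acid once the C7 oxygen is in place. The enabling feature is that O1–C2–C3–C4–C5 is a γ-butyrolactone skeleton when C2 is the carbonyl: C3 and C4 are then the α and β carbons of a butenolide, C5 can be an acetal carbon carrying a removable chiral alkoxy group, C7 (ketone level) is an acyl-anion site and C6 is one formaldehyde unit.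

## Retrosynthesis

**Phenol and acetates (20 ⇒ 19 ⇒ 18).** The aryl O–Si bond of 19 is cut last and the two O–acetyl bonds before it, which leads to diol 18. A triisopropylsilyl ether is preferred to a benzyl ether, because hydrogenolysis would attack both benzylic C–O bonds, and to a phenolic ester, which would be hard to tell from the two acetates. Both hydroxyls of 18 are acetylated together, so C6–OH and C7–OH need no differentiation. The forward steps must acetylate without ionising C7–O and desilylate without acyl transfer.

**C7–H (18 ⇒ 17).** Cutting the C7–H bond gives aryl ketone 17. This is better than cutting C7–aryl, because a Felkin–Anh addition of an anisyl nucleophile to a C7 aldehyde would give the C7 epimer, whereas hydride addition to the ketone should give 7S. Ketone 17 has one stereocentre fewer, and the forward reaction must be a 1,2-induction from C4.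

**C7=O as a dithiane (17 ⇒ 16).** The ketone is traced to the 1,3-dithiane 16. The dithiane protects C4 from epimerisation and β-elimination while C2 is built, and it is the group that lets C7 act as a nucleophile earlier. The forward step must hydrolyse the dithiane without acid strong enough to open the benzylic C2–O1 bond.

**C2–H and C2–aryl (16 ⇒ 14 ⇒ 10 + 13).** Cutting C2–H gives hemiketal 14, and cutting C2–aryl gives lactone 10 and aryllithium 13, which is made from bromide 12 and this from 4-bromophenol 11. This cut uses the lactone carbonyl as the acceptor for the second aryl ring. A cut at C2–O1 (cyclisation of a diol) is kept in reserve. Lactone 10 has only the C3 and C4 stereocentres. The forward steps must stop at single addition and deliver hydride so that the aryl group ends trans to C3.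

**Auxiliary and C6 protection (10 ⇒ 9 ⇒ 8).** The triethylsilyl ether of 10 is removed to give alcohol 9, and the C5 methylene of 9 is traced to the menthyl acetal of 8. The acetal carbon is reduced to CH2 only after it has relayed its configuration to C4 and C3. The forward step must do this without epimerising C4.

**Key disconnection (8 ⇒ 6 + 4 + 5).** The C4–C7 and C3–C6 bonds are cut together. This gives the lithiated dithiane 6, the menthyloxy butenolide 4 and formaldehyde 5. Both branches and both ring stereocentres are made in one flask from a purchasable chiral butenolide, which is the largest simplification in the route. The forward reaction must add 1,4, anti to the alkoxy group, and trap the enolate anti to the new C4 substituent.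

**Dithiane (6 ⇒ 3 ⇒ 1 + 2).** Anion 6 comes from dithiane 3 by deprotonation, and 3 from 4-methoxybenzaldehyde 1 and propane-1,3-dithiol 2.

## Roads not taken

Alternative 1: The cut is through O1–C5, C4–C5 and C7–O, with formaldehyde 5 as C5. The homoallylic benzylic alcohol A2, which already holds C2, C3 and an (E)-anisyl alkene, would condense with 5 in CF3CO2H/AcOH to an oxocarbenium ion. The alkene carbon C4 attacks it, the ring closes, and the anisyl-stabilised C7 cation is taken up by acetate to give triacetate A1; selective removal of the aryl acetate would finish the synthesis.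
- Merits: the ring, C4 and the C7 acetate arise in one operation, and from A2 the target is two steps away. In step count this road is clearly better than the chosen plan.
- Weak points: C7 is made by capture of a free, planar benzylic cation, and the anisyl acetate can re-ionise in the same medium, so its configuration is only weakly biased by C4. The C2 carbinol of A2 is a para-oxygenated benzylic alcohol in strong acid, and the oxocarbenium ion can undergo a 2-oxonia-Cope shift; both erode the C2/C3 relationship. A2 itself needs two stereocentres set beforehand.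
- Comparison: against the shorter sequence, the chosen plan sets a C7 centre made by hydride addition under 1,2-control and a route in which no benzylic C–O bond meets strong acid after C7 is oxygenated.

Alternative 2: The cut is through C2–C3 and C4–C5. SnCl4 would ionise the glyceraldehyde-derived aryl dioxolane A4 to an oxocarbenium ion whose carbon attacks the alkene; a 1,2-shift of the OCH2 carbon to the new cation then contracts the ring and gives the all-trans aldehyde A3. A4 is drawn with the (4S) carbinol centre that a chair with all substituents equatorial would require.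
- Merits: the ring and all three ring stereocentres come from one chiral-pool centre in one step. C2 and its aryl group are in place, trans to C3, as soon as the ring exists. Here this road is better, since the chosen plan needs steps 6 and 7 for that and accepts a stereochemical risk at C2.
- Weak points: the alkene of A4 is 1,2-disubstituted and carries an inductively withdrawing allylic silyloxy group, so the Prins step must create an unstabilised secondary cation at C4 or be fully concerted. C7 is delivered as an aldehyde α to an epimerisable centre. Felkin–Anh addition of an anisyl nucleophile would give the wrong C7 epimer, so oxidation and the same ketone reduction as in the chosen route would follow. Two silyl ethers must also be told apart.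
- Comparison: the chosen plan sets against it a key step of established reactivity and a C7 carbon that arrives with its aryl ring at the ketone level.

Alternative 3: The cut is through O1–C2 and C4–C5. Sn(OTf)2 would open the donor–acceptor cyclopropane A6 at the bond between the aryl carbon and the malonate carbon; the oxygen of formaldehyde 5 bonds to C2 and the malonate carbon to the formaldehyde carbon, giving oxolane diester A5.
- Merits: the step is catalytic in metal, uses no stoichiometric auxiliary, and fixes C2 stereospecifically. In these respects it is better than the chosen plan, which discards menthol.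
- Weak points: the annulation inverts the donor carbon, so the 2,3-trans product needs the cis cyclopropane A6 as a single enantiomer. That means a (Z)-alkene and an enantioselective malonate-carbene cyclopropanation, a difficult combination. The para-silyloxyphenyl donor favours full ionisation and loss of stereospecificity. Formaldehyde is a less established partner than aryl aldehydes. C4 emerges quaternary, so one ester must be removed, the other turned into the anisyl ketone, and the C7 reduction still follows.
- Comparison: the chosen plan sets against it a C4 centre that is formed as a CH stereocentre already bearing C7 and its aryl ring, with far less adjustment after the key step.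

Key step: step 2

Assumption: formaldehyde 5 is used as the dry monomer, generated by cracking paraformaldehyde and carried into the flask in a nitrogen stream; furanone 4 is taken as a purchasable single diastereomer.

## Route

Step 1
Reactants: 1 4-methoxybenzaldehyde; 2 propane-1,3-dithiol
Product: 3 2-(4-methoxyphenyl)-1,3-dithiane
Conditions: BF3·OEt2 (cat.), CH2Cl2, 0 °C → rt
Reagents that add atoms: none
Why: Lewis acid-catalysed dithioacetalisation of an aromatic aldehyde; water is the only by-product and no stereocentre is formed.

Step 2
Reactants: 3 2-(4-methoxyphenyl)-1,3-dithiane; 4 (5R)-5-{[(1R,2S,5R)-5-methyl-2-(propan-2-yl)cyclohexyl]oxy}furan-2(5H)-one; 5 formaldehyde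
Product: 8 (3S,4R,5R)-3-(hydroxymethyl)-4-[2-(4-methoxyphenyl)-1,3-dithian-2-yl]-5-{[(1R,2S,5R)-5-methyl-2-(propan-2-yl)cyclohexyl]oxy}oxolan-2-one, via 2-lithio-2-(4-methoxyphenyl)-1,3-dithiane 6 (not isolated), via lithium enolate of the conjugate adduct 7 (not isolated)
Conditions: n-BuLi, THF, −78 → −20 °C; 4, THF, −78 °C; CH2O (g), −78 → −50 °C; AcOH, −78 °C
Reagents that add atoms: none
Why: n-BuLi removes the C2 proton of 3, and the sulfur-stabilised benzylic anion 6, a soft and hindered nucleophile, adds to the β-carbon of butenolide 4 (C4–C7) to give lithium enolate 7, which is trapped cold by monomeric formaldehyde 5 in an aldol addition (C3–C6). The closest known reaction type is the tandem conjugate addition–enolate trapping of lithiated dithianes on 5-alkoxyfuran-2(5H)-ones. No ring is closed; both bonds are made on the existing lactone ring, so no mode of closure is at issue. C4 is controlled by the C5 acetal centre: the menthyloxy group covers one face of the planar butenolide and the anion enters anti to it, giving 4R. C3 is controlled by the new C4 centre: the bulky dithianyl group shields its own face of enolate 7, so formaldehyde is taken up anti to it, giving 3S and the 3,4-trans-4,5-trans lactone. The step needs 1,4- over 1,2-addition and no γ-deprotonation of 4, which the soft, weakly basic character of 6 and the low temperature secure; it needs anti delivery twice, which the acetal substituent and then the C4 substituent secure; and it needs a single hydroxymethylation, which follows because the aldolate formed is no longer an enolate. Quenching cold with AcOH guards against retro-aldol loss of the new C6 unit.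

Step 3
Reactants: 8 (3S,4R,5R)-3-(hydroxymethyl)-4-[2-(4-methoxyphenyl)-1,3-dithian-2-yl]-5-menthyloxyoxolan-2-one
Product: 9 (3S,4R)-3-(hydroxymethyl)-4-[2-(4-methoxyphenyl)-1,3-dithian-2-yl]oxolan-2-one
Conditions: NaBH4, aq KOH, THF/EtOH, 0 °C → rt; then 2 M HCl to pH 2, rt
Reagents that add atoms: none
Why: One-pot saponification, reduction and relactonisation, as known for 5-menthyloxy lactones: hydroxide opens the acyloxy acetal to a carboxylate and a C5 aldehyde with loss of menthol, borohydride present from the start reduces the aldehyde before C4 can enolise, and acid closes the γ-hydroxy acid to the lactone; C3 and C4 are not touched.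

Step 4
Reactants: 9 (3S,4R)-3-(hydroxymethyl)-4-[2-(4-methoxyphenyl)-1,3-dithian-2-yl]oxolan-2-one
Product: 10 (3S,4R)-4-[2-(4-methoxyphenyl)-1,3-dithian-2-yl]-3-[(triethylsilyloxy)methyl]oxolan-2-one
Conditions: Et3SiCl, imidazole, CH2Cl2, 0 °C
Reagents that add atoms: chlorotriethylsilane, CC[Si](Cl)(CC)CC
Why: Standard silylation of a primary alcohol; the triethylsilyl ether removes the acidic proton and the retro-aldol pathway before the aryllithium step and is labile enough to leave in the acidic quench of step 7.

Step 5
Reactants: 11 4-bromophenol
Product: 12 (4-bromophenoxy)tri(propan-2-yl)silane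
Conditions: i-Pr3SiCl, imidazole, DMF, rt
Reagents that add atoms: chlorotri(propan-2-yl)silane, CC(C)[Si](Cl)(C(C)C)C(C)C
Why: Standard phenol silylation; the triisopropylsilyl ether should survive n-BuLi, BF3·OEt2 and hydride and later leaves with buffered fluoride without harm to acetates.

Step 6
Reactants: 12 (4-bromophenoxy)tri(propan-2-yl)silane; 10 (3S,4R)-4-[2-(4-methoxyphenyl)-1,3-dithian-2-yl]-3-[(triethylsilyloxy)methyl]oxolan-2-one
Product: 14 (3S,4R)-4-[2-(4-methoxyphenyl)-1,3-dithian-2-yl]-3-[(triethylsilyloxy)methyl]-2-{4-[tri(propan-2-yl)silyloxy]phenyl}oxolan-2-ol (both C2 epimers, in equilibrium with the open γ-hydroxy ketone), via 4-[tri(propan-2-yl)silyloxy]phenyllithium 13 (not isolated)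
Conditions: 12, n-BuLi, THF, −78 °C; then 10, THF, −78 °C; aq NH4Cl, −78 °C
Reagents that add atoms: none
Why: Bromine–lithium exchange followed by single addition of an aryllithium to a γ-lactone; the lithium hemiketalate is stable at −78 °C, so the ketone appears only on quench and a second addition is avoided. The C2 configuration of 14 is immaterial because C2 becomes planar in step 7.

Step 7
Reactants: 14 (3S,4R)-4-[2-(4-methoxyphenyl)-1,3-dithian-2-yl]-3-[(triethylsilyloxy)methyl]-2-{4-[tri(propan-2-yl)silyloxy]phenyl}oxolan-2-ol
Product: 16 [(2R,3S,4R)-4-[2-(4-methoxyphenyl)-1,3-dithian-2-yl]-2-{4-[tri(propan-2-yl)silyloxy]phenyl}oxolan-3-yl]methanol, via triethylsilyl ether of the oxolane 15 (not isolated)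
Conditions: Et3SiH, BF3·OEt2, CH2Cl2, −78 → −30 °C; then MeOH, 1 M aq HCl, 0 °C
Reagents that add atoms: none
Why: Reductive deoxygenation (ionic hydrogenation) of a cyclic hemiketal through the 2-aryl oxocarbenium ion; in the envelope that keeps the very large C4 dithianyl group pseudo-equatorial, hydride should enter anti to that group, which puts the aryl group trans to C3 (2R), the all-trans arrangement that is also the thermodynamically preferred one. The acidic methanol quench removes the triethylsilyl group while the aryl silyl ether and the dithiane stay.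

Step 8
Reactants: 16 [(2R,3S,4R)-4-[2-(4-methoxyphenyl)-1,3-dithian-2-yl]-2-{4-[tri(propan-2-yl)silyloxy]phenyl}oxolan-3-yl]methanol
Product: 17 (4-methoxyphenyl)[(3R,4S,5R)-4-(hydroxymethyl)-5-{4-[tri(propan-2-yl)silyloxy]phenyl}oxolan-3-yl]methanone
Conditions: MeI, CaCO3, MeCN/H2O (4:1), 45 °C
Reagents that add atoms: water, O
Why: Alkylative dithiane hydrolysis: S-methylation makes a sulfonium leaving group, the anisyl-stabilised thionium ion is captured by water, and a second methylation releases the ketone; the buffered neutral medium spares the aryl silyl ether and the benzylic ring ether. C4 is now α to a ketone but already has the more stable trans configuration.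

Step 9
Reactants: 17 (4-methoxyphenyl)[(3R,4S,5R)-4-(hydroxymethyl)-5-{4-[tri(propan-2-yl)silyloxy]phenyl}oxolan-3-yl]methanone
Product: 18 (S)-[(3R,4S,5R)-4-(hydroxymethyl)-5-{4-[tri(propan-2-yl)silyloxy]phenyl}oxolan-3-yl](4-methoxyphenyl)methanol
Conditions: LiBH(s-Bu)3 (L-Selectride, excess), THF, −78 °C; aq NH4Cl
Reagents that add atoms: none
Why: Felkin–Anh-controlled reduction of an α-branched aryl ketone: with the more substituted ring carbon C3 anti to the incoming hydride, C5 next to the carbonyl oxygen and the C4 hydrogen next to the aryl ring, the bulky borohydride should attack the face that gives the 7S alcohol. The free C6 hydroxyl only consumes one equivalent of hydride.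

Step 10
Reactants: 18 (S)-[(3R,4S,5R)-4-(hydroxymethyl)-5-{4-[tri(propan-2-yl)silyloxy]phenyl}oxolan-3-yl](4-methoxyphenyl)methanol
Product: 19 (S)-[(3R,4S,5R)-4-(acetoxymethyl)-5-{4-[tri(propan-2-yl)silyloxy]phenyl}oxolan-3-yl](4-methoxyphenyl)methyl acetate
Conditions: Ac2O, pyridine, DMAP (cat.), CH2Cl2, 0 °C → rt
Reagents that add atoms: acetic anhydride, CC(=O)OC(C)=O
Why: Nucleophile-catalysed acylation of a primary and a secondary benzylic alcohol; the basic medium acylates at oxygen without ionising C7–O, so the C7 configuration is retained.

Step 11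
Reactants: 19 (S)-[(3R,4S,5R)-4-(acetoxymethyl)-5-{4-[tri(propan-2-yl)silyloxy]phenyl}oxolan-3-yl](4-methoxyphenyl)methyl acetate
Product: 20 (S)-[(3R,4S,5R)-4-(acetoxymethyl)-5-(4-hydroxyphenyl)oxolan-3-yl](4-methoxyphenyl)methyl acetate (the target)
Conditions: Bu4NF, AcOH (1:1), THF, 0 °C
Reagents that add atoms: none
Why: Fluoride cleavage of an aryl silyl ether, which is fast because phenoxide is a good leaving group; AcOH buffers the phenoxide so that the two acetates should neither migrate nor hydrolyse.

## Compound list

1 | 4-methoxybenzaldehyde | COc1ccc(C=O)cc1 | starting material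
2 | propane-1,3-dithiol | SCCCS | starting material
3 | 2-(4-methoxyphenyl)-1,3-dithiane | COc1ccc(cc1)C1SCCCS1 | intermediate
4 | (5R)-5-{[(1R,2S,5R)-5-methyl-2-(propan-2-yl)cyclohexyl]oxy}furan-2(5H)-one | O=C1C=C[C@H](O[C@@H]2C[C@H](C)CC[C@H]2C(C)C)O1 | starting material
5 | formaldehyde | C=O | starting material
6 | 2-lithio-2-(4-methoxyphenyl)-1,3-dithiane | COc1ccc(cc1)C1([Li])SCCCS1 | intermediate (not isolated)
7 | lithium (4R,5R)-4-[2-(4-methoxyphenyl)-1,3-dithian-2-yl]-5-{[(1R,2S,5R)-5-methyl-2-(propan-2-yl)cyclohexyl]oxy}-4,5-dihydrofuran-2-olate | COc1ccc(cc1)C1(SCCCS1)[C@H]1[C@H](O[C@@H]2C[C@H](C)CC[C@H]2C(C)C)OC(O[Li])=C1 | intermediate (not isolated)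
8 | (3S,4R,5R)-3-(hydroxymethyl)-4-[2-(4-methoxyphenyl)-1,3-dithian-2-yl]-5-{[(1R,2S,5R)-5-methyl-2-(propan-2-yl)cyclohexyl]oxy}oxolan-2-one | COc1ccc(cc1)C1(SCCCS1)[C@H]1[C@H](O[C@@H]2C[C@H](C)CC[C@H]2C(C)C)OC(=O)[C@@H]1CO | intermediate
9 | (3S,4R)-3-(hydroxymethyl)-4-[2-(4-methoxyphenyl)-1,3-dithian-2-yl]oxolan-2-one | COc1ccc(cc1)C1(SCCCS1)[C@H]1COC(=O)[C@@H]1CO | intermediate
10 | (3S,4R)-4-[2-(4-methoxyphenyl)-1,3-dithian-2-yl]-3-[(triethylsilyloxy)methyl]oxolan-2-one | COc1ccc(cc1)C1(SCCCS1)[C@H]1COC(=O)[C@@H]1CO[Si](CC)(CC)CC | intermediate
11 | 4-bromophenol | Oc1ccc(Br)cc1 | starting material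
12 | (4-bromophenoxy)tri(propan-2-yl)silane | CC(C)[Si](Oc1ccc(Br)cc1)(C(C)C)C(C)C | intermediate
13 | 4-[tri(propan-2-yl)silyloxy]phenyllithium | [Li]c1ccc(O[Si](C(C)C)(C(C)C)C(C)C)cc1 | intermediate (not isolated)
14 | (3S,4R)-4-[2-(4-methoxyphenyl)-1,3-dithian-2-yl]-3-[(triethylsilyloxy)methyl]-2-{4-[tri(propan-2-yl)silyloxy]phenyl}oxolan-2-ol (C2 epimers) | COc1ccc(cc1)C1(SCCCS1)[C@H]1COC(O)(c2ccc(O[Si](C(C)C)(C(C)C)C(C)C)cc2)[C@@H]1CO[Si](CC)(CC)CC | intermediate
15 | triethyl{[(2R,3S,4R)-4-[2-(4-methoxyphenyl)-1,3-dithian-2-yl]-2-{4-[tri(propan-2-yl)silyloxy]phenyl}oxolan-3-yl]methoxy}silane | COc1ccc(cc1)C1(SCCCS1)[C@H]1CO[C@@H](c2ccc(O[Si](C(C)C)(C(C)C)C(C)C)cc2)[C@@H]1CO[Si](CC)(CC)CC | intermediate (not isolated)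
16 | [(2R,3S,4R)-4-[2-(4-methoxyphenyl)-1,3-dithian-2-yl]-2-{4-[tri(propan-2-yl)silyloxy]phenyl}oxolan-3-yl]methanol | COc1ccc(cc1)C1(SCCCS1)[C@H]1CO[C@@H](c2ccc(O[Si](C(C)C)(C(C)C)C(C)C)cc2)[C@@H]1CO | intermediate
17 | (4-methoxyphenyl)[(3R,4S,5R)-4-(hydroxymethyl)-5-{4-[tri(propan-2-yl)silyloxy]phenyl}oxolan-3-yl]methanone | COc1ccc(cc1)C(=O)[C@H]1CO[C@@H](c2ccc(O[Si](C(C)C)(C(C)C)C(C)C)cc2)[C@@H]1CO | intermediate
18 | (S)-[(3R,4S,5R)-4-(hydroxymethyl)-5-{4-[tri(propan-2-yl)silyloxy]phenyl}oxolan-3-yl](4-methoxyphenyl)methanol | COc1ccc([C@@H](O)[C@H]2CO[C@@H](c3ccc(O[Si](C(C)C)(C(C)C)C(C)C)cc3)[C@@H]2CO)cc1 | intermediate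
19 | (S)-[(3R,4S,5R)-4-(acetoxymethyl)-5-{4-[tri(propan-2-yl)silyloxy]phenyl}oxolan-3-yl](4-methoxyphenyl)methyl acetate | COc1ccc([C@@H](OC(C)=O)[C@H]2CO[C@@H](c3ccc(O[Si](C(C)C)(C(C)C)C(C)C)cc3)[C@@H]2COC(C)=O)cc1 | intermediate
20 | (S)-[(3R,4S,5R)-4-(acetoxymethyl)-5-(4-hydroxyphenyl)oxolan-3-yl](4-methoxyphenyl)methyl acetate | COc1ccc([C@@H](OC(C)=O)[C@H]2CO[C@@H](c3ccc(O)cc3)[C@@H]2COC(C)=O)cc1 | target

## Step count and risks

Total: 11 steps. Longest linear sequence: 10 steps (steps 1–4 and 6–11, from 4-methoxybenzaldehyde 1); step 5 is a one-step side branch.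

**Step 2 (key step).** Trapping of enolate 7 may be incomplete, either through repolymerisation and poor mass transfer of gaseous formaldehyde at −78 °C or through protonation of the enolate by moisture carried in with it. Retro-aldol loss of C6 on warming before the quench is a second risk. Fallback: starting from 3 and 4, the conjugate addition is run as before, but enolate 7 is silylated with Me3SiCl to the trimethylsilyl ketene acetal F1. This is isolated crude and hydroxymethylated in a separate Mukaiyama aldol with aqueous formaldehyde 5 and Yb(OTf)3 (cat.) in THF, the electrophile again entering anti to the C4 group. The route is rejoined at 8.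

**Step 7.** Hydride delivery anti to the adjacent C3 branch, the usual bias of 3-alkyl-2-aryl oxocarbenium ions, may compete with delivery anti to the C4 dithianyl group and erode the selectivity at C2. On warming in the presence of silane, the new benzylic C2–O1 bond may also ionise and be reduced further. Fallback: starting from 14, NaBH4 in MeOH/THF reduces the open hydroxy-ketone tautomer to the 1,4-diol F2 (both carbinol epimers). BF3·OEt2 in CH2Cl2 at −20 °C, without silane, then ionises the para-silyloxybenzylic alcohol, and the primary C5 hydroxyl closes the ring under reversible, trans-selective conditions. This gives 15, and the methanolic HCl quench of step 7 then returns the route to 16.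

**Step 9.** Facial discrimination may be modest, because both α-substituents of C4 are ring carbons and the lithium alkoxide formed at C6 may perturb the Felkin–Anh arrangement. Fallback: starting from 17, control is moved from substrate to catalyst by asymmetric transfer hydrogenation with RuCl[(S,S)-TsDPEN](p-cymene) in HCO2H/Et3N, which reduces aryl ketones to the (S)-carbinol and leads directly to 18. No new compound is made (entry F0).

**Step 3.** The transient C5 aldehyde may enolise under the basic conditions before it is reduced, which would epimerise C4; β-elimination toward the dithiane is a lesser risk. Fallback: starting from 8, the acetal is first hydrolysed under acid (CF3CO2H/H2O, warm) to the 5-hydroxy lactone F3 (C5 epimers). This is reduced with NaBH4 in buffered aqueous THF without added hydroxide and relactonised on acidification, rejoining the route at 9.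

**Step 6.** The hemiketalate may collapse early and take up a second aryllithium, or the basic aryllithium may enolise the lactone and return starting material. Fallback: starting from 10, the lactone is opened with MeNH(OMe)·HCl and i-PrMgCl to the γ-hydroxy Weinreb amide F4, which is used at once. Two equivalents of 13 then give, after stable chelate formation and quench, the hydroxy ketone that closes to 14, where the route is rejoined.

## Further compounds

F1 | step 2 | {[(4R,5R)-4-[2-(4-methoxyphenyl)-1,3-dithian-2-yl]-5-{[(1R,2S,5R)-5-methyl-2-(propan-2-yl)cyclohexyl]oxy}-4,5-dihydrofuran-2-yl]oxy}trimethylsilane | COc1ccc(cc1)C1(SCCCS1)[C@H]1[C@H](O[C@@H]2C[C@H](C)CC[C@H]2C(C)C)OC(O[Si](C)(C)C)=C1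
F2 | step 7 | (2S,3R)-3-[2-(4-methoxyphenyl)-1,3-dithian-2-yl]-2-[(triethylsilyloxy)methyl]-1-{4-[tri(propan-2-yl)silyloxy]phenyl}butane-1,4-diol (C1 epimers) | COc1ccc(cc1)C1(SCCCS1)[C@@H](CO)[C@@H](CO[Si](CC)(CC)CC)C(O)c1ccc(O[Si](C(C)C)(C(C)C)C(C)C)cc1
F0 | step 9 | none | none
F3 | step 3 | (3S,4R)-5-hydroxy-3-(hydroxymethyl)-4-[2-(4-methoxyphenyl)-1,3-dithian-2-yl]oxolan-2-one (C5 epimers) | COc1ccc(cc1)C1(SCCCS1)[C@H]1C(O)OC(=O)[C@@H]1CO
F4 | step 6 | (2S,3R)-4-hydroxy-N-methoxy-3-[2-(4-methoxyphenyl)-1,3-dithian-2-yl]-N-methyl-2-[(triethylsilyloxy)methyl]butanamide | COc1ccc(cc1)C1(SCCCS1)[C@@H](CO)[C@@H](CO[Si](CC)(CC)CC)C(=O)N(C)OC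
A1 | alternative 1 | (S)-[(3R,4S,5R)-4-(acetoxymethyl)-5-(4-acetoxyphenyl)oxolan-3-yl](4-methoxyphenyl)methyl acetate | COc1ccc([C@@H](OC(C)=O)[C@H]2CO[C@@H](c3ccc(OC(C)=O)cc3)[C@@H]2COC(C)=O)cc1
A2 | alternative 1 | 4-[(1R,2S,3E)-2-(acetoxymethyl)-1-hydroxy-4-(4-methoxyphenyl)but-3-en-1-yl]phenyl acetate | O[C@@H](c1ccc(OC(C)=O)cc1)[C@H](COC(C)=O)/C=C/c1ccc(OC)cc1
A3 | alternative 2 | (3R,4S,5R)-4-[(tert-butyldiphenylsilyloxy)methyl]-5-{4-[tri(propan-2-yl)silyloxy]phenyl}oxolane-3-carbaldehyde | O=C[C@H]1CO[C@@H](c2ccc(O[Si](C(C)C)(C(C)C)C(C)C)cc2)[C@@H]1CO[Si](c1ccccc1)(c1ccccc1)C(C)(C)C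
A4 | alternative 2 | (4S)-4-[(E)-3-(tert-butyldiphenylsilyloxy)prop-1-enyl]-2-{4-[tri(propan-2-yl)silyloxy]phenyl}-1,3-dioxolane (acetal carbon as a mixture) | CC(C)[Si](Oc1ccc(cc1)C1OC[C@@H](O1)/C=C/CO[Si](c1ccccc1)(c1ccccc1)C(C)(C)C)(C(C)C)C(C)C
A5 | alternative 3 | dimethyl (4S,5R)-4-[(tert-butyldimethylsilyloxy)methyl]-5-{4-[tri(propan-2-yl)silyloxy]phenyl}oxolane-3,3-dicarboxylate | COC(=O)C1(C(=O)OC)CO[C@@H](c2ccc(O[Si](C(C)C)(C(C)C)C(C)C)cc2)[C@@H]1CO[Si](C)(C)C(C)(C)C
A6 | alternative 3 | dimethyl cis-2-[(tert-butyldimethylsilyloxy)methyl]-3-{4-[tri(propan-2-yl)silyloxy]phenyl}cyclopropane-1,1-dicarboxylate (single enantiomer) | COC(=O)C1(C(=O)OC)[C@H](c2ccc(O[Si](C(C)C)(C(C)C)C(C)C)cc2)[C@@H]1CO[Si](C)(C)C(C)(C)C
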